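**Plan**
1. The target (labdane numbering) is cut at C12–C13 (butenolide onto a C12 alkylzinc) and at the C6 carbinol, which is traced through a C6 ketone back to the C6=C7 bond of a ring B 6,8-diene.
2. Ring B (C5–C10) of that diene holds a quaternary C10, H5 cis to the C10 methyl, and the C8=C9 bond. This is the imprint of a C10=C5–C6=C7–C8=C9 triene on ring A that has closed C9–C10 and passed H9 to C5, so C9–C10 is cut and H5 returned to C9.
3. The triene is cut at C5–C6 and C7–C8 around one acetylene (C6≡C7, later cis-reduced). The pieces are the actinol enol triflate, ethynyltrimethylsilane and an (E)-α-bromoacrylate carrying C8, C9, C11, C12 and C17.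
4. Forward: ring A alkyne, dienyne, (6Z)-triene; ring B by thermal closure; C6 oxygen by osmylation, hydride shift to the ketone and late reduction; butenolide by Negishi coupling; desilylation.
5. Stereochemistry: C2 comes from actinol; C10 and C5 from the key step (ring A conformation, disrotation, suprafacial shift); C6 from hydride delivery to the convex face; both triene geometries from the olefination and the cis-reduction.

Key step: step 11

Remark: labdane numbering is used throughout (decalin C1–C10, side chain C11–C16, hydroxymethyl C17). α and β mean below and above the plane in the usual drawing with the C10 methyl up. Read this way, the SMILES makes the target the 2α,6α,17-triol with H5 β (cis ring fusion).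

**Step 1**
Reactants: 1 (4R,6R)-4-hydroxy-2,2,6-trimethylcyclohexanone (actinol)
Product: 2 (4R,6R)-4-(tert-butyldimethylsilyloxy)-2,2,6-trimethylcyclohexanone
Conditions: t-BuMe2SiCl, imidazole, DMF, 23 °C
Reagents that add atoms: tert-butyldimethylsilyl chloride, CC(C)(C)[Si](C)(C)Cl
Why: Imidazole-promoted silylation of the secondary alcohol gives a TBS ether that should last until the final fluoride treatment (silyl ether protection).

**Step 2**
Reactants: 2 (4R,6R)-4-(tert-butyldimethylsilyloxy)-2,2,6-trimethylcyclohexanone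
Product: 4 (4R)-4-(tert-butyldimethylsilyloxy)-2,6,6-trimethylcyclohex-1-en-1-yl trifluoromethanesulfonate, via lithium enolate 3 (not isolated)
Conditions: LiN(i-Pr)2, THF, −78 → 0 °C; PhNTf2, 0 → 23 °C
Reagents that add atoms: N-phenylbis(trifluoromethanesulfonimide), O=S(=O)(N(c1ccccc1)S(=O)(=O)C(F)(F)F)C(F)(F)F
Why: The ketone can enolise only toward the methyl-bearing carbon (the other α-carbon is quaternary), so enolate O-triflation gives the single tetrasubstituted enol triflate; the silyloxy group is too remote to be eliminated.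

**Step 3**
Reactants: 4 (4R)-4-(tert-butyldimethylsilyloxy)-2,6,6-trimethylcyclohex-1-en-1-yl trifluoromethanesulfonate; 5 ethynyltrimethylsilane
Product: 6 (4R)-4-(tert-butyldimethylsilyloxy)-2,6,6-trimethyl-1-[(trimethylsilyl)ethynyl]cyclohex-1-ene
Conditions: Pd(PPh3)4 (5 mol %), CuI (10 mol %), Et3N, DMF, 50 °C
Reagents that add atoms: none
Why: Sonogashira coupling of hindered 2,6,6-trimethylcyclohexenyl triflates with a small terminal alkyne is well established and forms C5–C6.

**Step 4**
Reactants: 6 (4R)-4-(tert-butyldimethylsilyloxy)-2,6,6-trimethyl-1-[(trimethylsilyl)ethynyl]cyclohex-1-ene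
Product: 7 (4R)-4-(tert-butyldimethylsilyloxy)-1-ethynyl-2,6,6-trimethylcyclohex-1-ene
Conditions: K2CO3 (cat.), MeOH, 23 °C
Reagents that add atoms: none
Why: Base-catalysed methanolysis cleaves only the C(sp)–Si bond and leaves the TBS ether (protiodesilylation of an alkynylsilane).

**Step 5**
Reactants: 8 methyl bis(2,2,2-trifluoroethyl)phosphonoacetate
Product: 10 methyl bromo[bis(2,2,2-trifluoroethoxy)phosphoryl]acetate, via dibromophosphonoacetate 9 (not isolated)
Conditions: Br2, aq NaOH, 0 °C; then SnCl2, EtOH/H2O, 0 °C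
Reagents that add atoms: bromine, BrBr
Why: Exhaustive α-bromination with hypobromite followed by removal of one bromine with SnCl2 should give the monobromophosphonate without the mixtures of direct monobromination (halogenation, then reductive dehalogenation of a phosphonoacetate).

**Step 6**
Reactants: 10 methyl bromo[bis(2,2,2-trifluoroethoxy)phosphoryl]acetate; 11 3-(tert-butyldimethylsilyloxy)propanal
Product: 13 methyl (2E)-2-bromo-5-(tert-butyldimethylsilyloxy)pent-2-enoate (ester cis to the chain), via potassium phosphonate carbanion 12 (not isolated)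
Conditions: t-BuOK, 18-crown-6, THF, −78 °C; then 11
Reagents that add atoms: none
Why: Horner–Wadsworth–Emmons olefination with a bis(trifluoroethyl) α-bromophosphonate under dissociating conditions (Still–Gennari-type kinetic control) places the ester cis to the alkyl chain, giving the (E)-α-bromoacrylate that later fixes C7 trans to C11.

**Step 7**
Reactants: 7 (4R)-4-(tert-butyldimethylsilyloxy)-1-ethynyl-2,6,6-trimethylcyclohex-1-ene; 13 methyl (2E)-2-bromo-5-(tert-butyldimethylsilyloxy)pent-2-enoate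
Product: 14 methyl (2Z)-2-{[(4R)-4-(tert-butyldimethylsilyloxy)-2,6,6-trimethylcyclohex-1-en-1-yl]ethynyl}-5-(tert-butyldimethylsilyloxy)pent-2-enoate (alkyne trans to the chain)
Conditions: Pd(PPh3)4 (5 mol %), CuI (10 mol %), Et3N, THF, 23 °C
Reagents that add atoms: none
Why: Sonogashira coupling of the activated α-bromoacrylate proceeds with retention of alkene geometry and forms C7–C8.

**Step 8**
Reactants: 14 dienyne ester
Product: 15 (2Z)-2-{[(4R)-4-(tert-butyldimethylsilyloxy)-2,6,6-trimethylcyclohex-1-en-1-yl]ethynyl}-5-(tert-butyldimethylsilyloxy)pent-2-en-1-ol (C17 alcohol)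
Conditions: i-Bu2AlH (2.5 equiv), CH2Cl2, −78 °C; Rochelle salt
Reagents that add atoms: none
Why: 1,2-Reduction of the conjugated ester by i-Bu2AlH gives the allylic alcohol without touching the enyne; C17 is taken to the alcohol level here because a C17 carbonyl would hold the later ring B diene in the linearly conjugated 5,7-position.

**Step 9**
Reactants: 15 dienyne alcohol
Product: 16 tert-butyldiphenylsilyl ether of 15 (C5(=C10)–C6≡C7–C8(CH2OTBDPS)=C9H–CH2CH2OTBS, C7 trans to C11)
Conditions: t-BuPh2SiCl, imidazole, CH2Cl2, 23 °C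
Reagents that add atoms: tert-butyldiphenylsilyl chloride, CC(C)(C)[Si](Cl)(c1ccccc1)c1ccccc1
Why: Silylation of the primary allylic alcohol with a TBDPS group that outlasts the later selective removal of the primary TBS ether at C12 (orthogonal silyl protection).

**Step 10**
Reactants: 16 dienyne bis-silyl ether
Product: 17 (6Z)-triene: ring A as in 7 carrying at C5 the chain (Z)-CH=CH–C(CH2OTBDPS)=CH–CH2CH2OTBS, C7 trans to C11 (H9 inside)
Conditions: Zn dust activated with Cu(OAc)2 and AgNO3, MeOH/H2O (1:1), 23–35 °C, dark; used at once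
Reagents that add atoms: none
Why: Activated zinc reduces the triple bond of conjugated dienynes to the cis alkene without over-reduction or isomerisation (cis semi-reduction).

**Step 11**
Reactants: 17 (6Z)-triene
Product: 19 cis-fused 6,8-diene (C6=C7 and C8=C9, 2α-OTBS, 5β-H, 10β-CH3, C9–CH2CH2OTBS, C8–CH2OTBDPS), via 5,7-diene 18 (not isolated)
Conditions: degassed decalin, BHT (cat.), sealed tube, 140 °C then 210 °C
Reagents that add atoms: none
Why: On heating, the helical s-cis,s-cis conformer of 17 closes C9–C10 in a thermal disrotatory 6π electrocyclisation to the 5,7-diene 18, whose only ring sp3 hydrogen (H9) then migrates suprafacially to C5 in a [1,5]-sigmatropic shift, moving the diene to C6=C7/C8=C9. The closest known reaction types are the thermal ring closure of previtamin D-type trienes to 9,10-cis cyclohexadienes and the [1,5]-hydrogen shift of 1,3-cyclohexadienes. Ring B closes in the disrotatory six-electron mode, so the two inside groups, the C10 methyl and H9 (inside because step 6 placed C7 trans to C11), end cis. C10 is set by the face of ring A that C9 reaches: the equatorial C2 silyloxy group fixes the half-chair with the pseudoaxial C4 methyl on the β face and the pseudoequatorial one just below the alkene plane, so the twisted chain tips toward the α face (moving H6 away from that methyl) and C9 bonds to C10 from below, anti to the pseudoaxial methyl, leaving the C10 methyl β. C5 is set by the suprafacial shift, which hands H9 to the same (β) face of C5, cis to the C10 methyl. The step needs this helix sense and a complete shift; the ring A conformation supplies the first, and relief of allylic strain between the C4 methyls and a C5=C6 bond, together with the new tetrasubstituted C8=C9 bond, should drive the second.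

**Step 12**
Reactants: 19 cis-fused 6,8-diene
Product: 20 6β,7β-diol of 19 (C8=C9 retained)
Conditions: OsO4 (5 mol %), N-methylmorpholine N-oxide, acetone/H2O (8:1), 23 °C
Reagents that add atoms: osmium tetroxide (catalytic oxygen carrier), O=[Os](=O)(=O)=O; N-methylmorpholine N-oxide, C[N+]1([O-])CCOCC1; water, O
Why: Catalytic OsO4 dihydroxylation takes the cis-disubstituted C6=C7 bond and leaves the tetrasubstituted C8=C9 bond, which it attacks far more slowly; addition should come from the convex β face, but either cis-diol serves because C6 and C7 lose their configuration in step 13.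

**Step 13**
Reactants: 20 6,7-diol
Product: 22 6-ketone (2α-OTBS, 5β-H, 10β-CH3, C7H2, C8=C9, C9–CH2CH2OTBS, C8–CH2OTBDPS), via allylic mesylate 21 (not isolated)
Conditions: Ms2O (1.3 equiv), 2,6-lutidine, CH2Cl2, −40 → 23 °C
Reagents that add atoms: none
Why: The less hindered allylic C7 hydroxyl is sulfonylated and the allylic mesylate ionises with a 1,2-hydride shift from C6 (semipinacol rearrangement of a cis-diol monosulfonate, H6 antiperiplanar to the pseudoaxial leaving group), giving the β,γ-unsaturated C6 ketone with C8=C9 and C5 untouched.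

**Step 14**
Reactants: 22 6-ketone
Product: 23 12-alcohol (22 with C12–OH)
Conditions: HF·pyridine, pyridine, THF, 0 °C
Reagents that add atoms: none
Why: Buffered HF·pyridine removes the primary TBS ether much faster than the secondary TBS and the TBDPS ethers (selective desilylation).

**Step 15**
Reactants: 23 12-alcohol
Product: 24 12-iodide (22 with C12–I)
Conditions: I2, PPh3, imidazole, CH2Cl2, 0 → 23 °C
Reagents that add atoms: iodine, II
Why: Appel-type iodination of the primary alcohol under near-neutral conditions tolerates the ketone, the alkene and the silyl ethers.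

**Step 16**
Reactants: 24 12-iodide; 25 4-bromofuran-2(5H)-one
Product: 27 2α-(tert-butyldimethylsilyloxy)-17-(tert-butyldiphenylsilyloxy)-6-oxo-5β-labda-8,13-dien-15,16-olide, via alkylzinc iodide 26 (not isolated)
Conditions: Zn dust (activated with BrCH2CH2Br and Me3SiCl), LiCl, THF, 40 °C; then 25, Pd2(dba)3 (2.5 mol %), P(2-furyl)3 (10 mol %), THF, 23 °C
Reagents that add atoms: none
Why: Zinc insertion into the primary iodide gives an alkylzinc iodide that tolerates the ketone, and Negishi coupling at the β-position of the bromobutenolide forms C12–C13 (Pd-catalysed sp3–sp2 cross-coupling).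

**Step 17**
Reactants: 27 6-oxo butenolide
Product: 28 6α-hydroxy-2α-(tert-butyldimethylsilyloxy)-17-(tert-butyldiphenylsilyloxy)-5β-labda-8,13-dien-15,16-olide
Conditions: NaBH4, CeCl3·7H2O, MeOH/THF, −40 °C
Reagents that add atoms: none
Why: Luche reduction is selective for the ketone over the butenolide, and hydride should enter C6 from the convex β face (equatorial attack, the α-axial path being blocked by the syn-axial C1 methylene of ring A), giving the 6α (axial) alcohol as in other 6-oxo-4,4-dimethyldecalins.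

**Step 18**
Reactants: 28 6α-alcohol
Product: 29 2α,6α,17-trihydroxy-5β-labda-8,13-dien-15,16-olide (CNP0293367.1)
Conditions: HF·pyridine, THF, 0 → 23 °C
Reagents that add atoms: none
Why: Fluoride cleavage of the remaining TBS and TBDPS ethers under mildly acidic conditions that do not open or isomerise the butenolide (global desilylation).

**Compound list**
1 | (4R,6R)-4-hydroxy-2,2,6-trimethylcyclohexanone (actinol) | CC1(C)C[C@H](O)C[C@@H](C)C1=O | starting material
2 | (4R,6R)-4-(tert-butyldimethylsilyloxy)-2,2,6-trimethylcyclohexanone | CC1(C)C[C@H](O[Si](C)(C)C(C)(C)C)C[C@@H](C)C1=O | intermediate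
3 | lithium enolate of 2 (enolised toward the methyl-bearing carbon) | [Li+].CC1=C([O-])C(C)(C)C[C@H](O[Si](C)(C)C(C)(C)C)C1 | intermediate
4 | (4R)-4-(tert-butyldimethylsilyloxy)-2,6,6-trimethylcyclohex-1-en-1-yl trifluoromethanesulfonate (ring A; OTf on C5, C10=C5, silyloxy on C2) | CC1=C(OS(=O)(=O)C(F)(F)F)C(C)(C)C[C@H](O[Si](C)(C)C(C)(C)C)C1 | intermediate
5 | ethynyltrimethylsilane | C#C[Si](C)(C)C | starting material
6 | (4R)-4-(tert-butyldimethylsilyloxy)-2,6,6-trimethyl-1-[(trimethylsilyl)ethynyl]cyclohex-1-ene | CC1=C(C#C[Si](C)(C)C)C(C)(C)C[C@H](O[Si](C)(C)C(C)(C)C)C1 | intermediate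
7 | (4R)-4-(tert-butyldimethylsilyloxy)-1-ethynyl-2,6,6-trimethylcyclohex-1-ene | CC1=C(C#C)C(C)(C)C[C@H](O[Si](C)(C)C(C)(C)C)C1 | intermediate
8 | methyl bis(2,2,2-trifluoroethyl)phosphonoacetate | COC(=O)CP(=O)(OCC(F)(F)F)OCC(F)(F)F | starting material
9 | methyl dibromo[bis(2,2,2-trifluoroethoxy)phosphoryl]acetate | COC(=O)C(Br)(Br)P(=O)(OCC(F)(F)F)OCC(F)(F)F | intermediate
10 | methyl bromo[bis(2,2,2-trifluoroethoxy)phosphoryl]acetate | COC(=O)C(Br)P(=O)(OCC(F)(F)F)OCC(F)(F)F | intermediate
11 | 3-(tert-butyldimethylsilyloxy)propanal | O=CCCO[Si](C)(C)C(C)(C)C | starting material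
12 | potassium salt of the carbanion of 10 | [K+].COC(=O)[C-](Br)P(=O)(OCC(F)(F)F)OCC(F)(F)F | intermediate
13 | methyl (2E)-2-bromo-5-(tert-butyldimethylsilyloxy)pent-2-enoate | COC(=O)/C(Br)=C\CCO[Si](C)(C)C(C)(C)C | intermediate
14 | methyl (2Z)-2-{[(4R)-4-(tert-butyldimethylsilyloxy)-2,6,6-trimethylcyclohex-1-en-1-yl]ethynyl}-5-(tert-butyldimethylsilyloxy)pent-2-enoate | CC1=C(C#C/C(C(=O)OC)=C/CCO[Si](C)(C)C(C)(C)C)C(C)(C)C[C@H](O[Si](C)(C)C(C)(C)C)C1 | intermediate
15 | (2Z)-2-{[(4R)-4-(tert-butyldimethylsilyloxy)-2,6,6-trimethylcyclohex-1-en-1-yl]ethynyl}-5-(tert-butyldimethylsilyloxy)pent-2-en-1-ol | CC1=C(C#C/C(CO)=C/CCO[Si](C)(C)C(C)(C)C)C(C)(C)C[C@H](O[Si](C)(C)C(C)(C)C)C1 | intermediate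
16 | tert-butyldiphenylsilyl ether of 15 | CC1=C(C#C/C(CO[Si](c2ccccc2)(c2ccccc2)C(C)(C)C)=C/CCO[Si](C)(C)C(C)(C)C)C(C)(C)C[C@H](O[Si](C)(C)C(C)(C)C)C1 | intermediate
17 | (6Z)-triene: C10=C5–C6=C7–C8(CH2OTBDPS)=C9H–CH2CH2OTBS on ring A (2-OTBS), C6=C7 cis, C7 trans to C11 | CC1(C)C[C@H](O[Si](C)(C)C(C)(C)C)CC(C)=C1/C=C\C(CO[Si](c1ccccc1)(c1ccccc1)C(C)(C)C)=C\CCO[Si](C)(C)C(C)(C)C | intermediate
18 | 5,7-diene: C5=C6 and C7=C8, 2α-OTBS, 10β-CH3, 9β-H, 9α-CH2CH2OTBS, C8–CH2OTBDPS | CC1(C)C[C@H](O[Si](C)(C)C(C)(C)C)C[C@]2(C)[C@H](CCO[Si](C)(C)C(C)(C)C)C(CO[Si](c3ccccc3)(c3ccccc3)C(C)(C)C)=CC=C12 | intermediate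
19 | cis-fused 6,8-diene: C6=C7 and C8=C9, 2α-OTBS, 5β-H, 10β-CH3, C9–CH2CH2OTBS, C8–CH2OTBDPS | CC1(C)C[C@H](O[Si](C)(C)C(C)(C)C)C[C@]2(C)C(CCO[Si](C)(C)C(C)(C)C)=C(CO[Si](c3ccccc3)(c3ccccc3)C(C)(C)C)C=C[C@H]12 | intermediate
20 | 6β,7β-diol of 19 | CC1(C)C[C@H](O[Si](C)(C)C(C)(C)C)C[C@]2(C)C(CCO[Si](C)(C)C(C)(C)C)=C(CO[Si](c3ccccc3)(c3ccccc3)C(C)(C)C)[C@@H](O)[C@@H](O)[C@H]12 | intermediate
21 | 7β-methanesulfonate of 20 (6β-OH free) | CC1(C)C[C@H](O[Si](C)(C)C(C)(C)C)C[C@]2(C)C(CCO[Si](C)(C)C(C)(C)C)=C(CO[Si](c3ccccc3)(c3ccccc3)C(C)(C)C)[C@@H](OS(C)(=O)=O)[C@@H](O)[C@H]12 | intermediate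
22 | 6-ketone: 2α-OTBS, 5β-H, 10β-CH3, C8=C9, C9–CH2CH2OTBS, C8–CH2OTBDPS | CC1(C)C[C@H](O[Si](C)(C)C(C)(C)C)C[C@]2(C)C(CCO[Si](C)(C)C(C)(C)C)=C(CO[Si](c3ccccc3)(c3ccccc3)C(C)(C)C)CC(=O)[C@H]12 | intermediate
23 | 12-alcohol: 22 with C9–CH2CH2OH | CC1(C)C[C@H](O[Si](C)(C)C(C)(C)C)C[C@]2(C)C(CCO)=C(CO[Si](c3ccccc3)(c3ccccc3)C(C)(C)C)CC(=O)[C@H]12 | intermediate
24 | 12-iodide: 22 with C9–CH2CH2I | CC1(C)C[C@H](O[Si](C)(C)C(C)(C)C)C[C@]2(C)C(CCI)=C(CO[Si](c3ccccc3)(c3ccccc3)C(C)(C)C)CC(=O)[C@H]12 | intermediate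
25 | 4-bromofuran-2(5H)-one | O=C1C=C(Br)CO1 | starting material
26 | alkylzinc iodide: 22 with C9–CH2CH2ZnI | CC1(C)C[C@H](O[Si](C)(C)C(C)(C)C)C[C@]2(C)C(CC[Zn]I)=C(CO[Si](c3ccccc3)(c3ccccc3)C(C)(C)C)CC(=O)[C@H]12 | intermediate
27 | 2α-(tert-butyldimethylsilyloxy)-17-(tert-butyldiphenylsilyloxy)-6-oxo-5β-labda-8,13-dien-15,16-olide | CC1(C)C[C@H](O[Si](C)(C)C(C)(C)C)C[C@]2(C)C(CCC3=CC(=O)OC3)=C(CO[Si](c4ccccc4)(c4ccccc4)C(C)(C)C)CC(=O)[C@H]12 | intermediate
28 | 6α-hydroxy-2α-(tert-butyldimethylsilyloxy)-17-(tert-butyldiphenylsilyloxy)-5β-labda-8,13-dien-15,16-olide | CC1(C)C[C@H](O[Si](C)(C)C(C)(C)C)C[C@]2(C)C(CCC3=CC(=O)OC3)=C(CO[Si](c4ccccc4)(c4ccccc4)C(C)(C)C)C[C@H](O)[C@H]12 | intermediate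
29 | 2α,6α,17-trihydroxy-5β-labda-8,13-dien-15,16-olide (CNP0293367.1) | CC1(C)C[C@H](O)C[C@]2(C)C(CCC3=CC(=O)OC3)=C(CO)C[C@H](O)[C@H]12 | target

**Totals and risks**
Total step count: 18. Longest linear sequence: 16 steps (steps 1–4 and 7–18, from 1).

Step 11. What may go wrong: the ring closure is the easy half, but the [1,5]-shift needs a much higher temperature and is reversible. The reaction may therefore stall at the 5,7-diene or settle at a mixture of the two dienes. Long heating also lets reversible hydrogen shifts from the C10 methyl erode the C8=C9 geometry of the triene before it closes. Fallback (sets out from 18, isolated from a run held at 140 °C; returns at 19): the shift is carried out on iron instead of thermally. Fe2(CO)9 in warm benzene should bind the less hindered β face of the diene (the face of H9 and the C10 methyl) to give the tricarbonyliron complex of the 5,7-diene F1. At about 140 °C in di-n-butyl ether such complexes pass their endo allylic hydrogen across the metal-bound face through an allyl iron hydride. This delivers H9 to C5 on the β face and leaves the metal on the less substituted diene, the tricarbonyliron complex of the 6,8-diene F2. CuCl2 in ethanol then frees 19.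

Step 13. What may go wrong: the allylic cation may lose a proton from C11 (elimination to a cross-conjugated triene) or be captured by sulfonate before H6 migrates, and sulfonylation may not distinguish the two hydroxyls well enough. Fallback (sets out from 20, returns at 22): radical instead of cationic removal of the C7 oxygen, then oxidation. 1,1'-Thiocarbonyldiimidazole (toluene, 80 °C) should give the cyclic thionocarbonate F3. Bu3SnH with AIBN at 110 °C cleaves the allylic C7–O bond; the allyl radical takes hydrogen at its unhindered C7 end, which keeps C8=C9. This leaves the S-tributylstannyl thiocarbonate of the C6 alcohol F4, which loses carbonyl sulfide on aqueous work-up to give the 6β-alcohol F5. Dess–Martin periodinane then gives 22.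

Step 17. What may go wrong: hydride may enter from the concave α face (loss of facial selectivity at C6), or add in the conjugate sense to the butenolide if the hindered ketone forces a higher temperature. Fallback (sets out from 22, returns at 29): the ketone is reduced with a bulky hydride before the butenolide exists, and the alcohol is carried protected. LiBH(s-Bu)3 (THF, −78 °C) should give the 6α-alcohol F6 by equatorial attack. t-BuMe2SiOTf with 2,6-lutidine gives the 2,6-bis-TBS ether F7. HF·pyridine/pyridine removes only the primary TBS group, giving the 12-alcohol F8, and I2/PPh3/imidazole gives the 12-iodide F9. Zinc insertion gives the alkylzinc iodide F10, which couples with 25 as in step 16 to the fully silylated butenolide F11. HF·pyridine then removes the three silyl groups to give 29.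

**Further compounds**
F1 | step 11 | tricarbonyl(η4-5,7-diene 18)iron, metal on the β face | CC1(C)C[C@H](O[Si](C)(C)C(C)(C)C)C[C@]2(C)[C@H](CCO[Si](C)(C)C(C)(C)C)C(CO[Si](c3ccccc3)(c3ccccc3)C(C)(C)C)=CC=C12.[Fe].[C-]#[O+].[C-]#[O+].[C-]#[O+]
F2 | step 11 | tricarbonyl(η4-6,8-diene 19)iron, metal on the β face | CC1(C)C[C@H](O[Si](C)(C)C(C)(C)C)C[C@]2(C)C(CCO[Si](C)(C)C(C)(C)C)=C(CO[Si](c3ccccc3)(c3ccccc3)C(C)(C)C)C=C[C@H]12.[Fe].[C-]#[O+].[C-]#[O+].[C-]#[O+]
F3 | step 13 | cyclic 6β,7β-thionocarbonate of diol 20 | CC1(C)C[C@H](O[Si](C)(C)C(C)(C)C)C[C@]2(C)C(CCO[Si](C)(C)C(C)(C)C)=C(CO[Si](c3ccccc3)(c3ccccc3)C(C)(C)C)[C@H]3OC(=S)O[C@H]3[C@H]12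
F4 | step 13 | 6β-O-[(tributylstannylthio)carbonyl] derivative with C7H2 and C8=C9 | CC1(C)C[C@H](O[Si](C)(C)C(C)(C)C)C[C@]2(C)C(CCO[Si](C)(C)C(C)(C)C)=C(CO[Si](c3ccccc3)(c3ccccc3)C(C)(C)C)C[C@@H](OC(=O)S[Sn](CCCC)(CCCC)CCCC)[C@H]12
F5 | step 13 | 6β-alcohol (2α-OTBS, 12-OTBS, 17-OTBDPS, C8=C9) | CC1(C)C[C@H](O[Si](C)(C)C(C)(C)C)C[C@]2(C)C(CCO[Si](C)(C)C(C)(C)C)=C(CO[Si](c3ccccc3)(c3ccccc3)C(C)(C)C)C[C@@H](O)[C@H]12
F6 | step 17 | 6α-alcohol (2α-OTBS, 12-OTBS, 17-OTBDPS, C8=C9) | CC1(C)C[C@H](O[Si](C)(C)C(C)(C)C)C[C@]2(C)C(CCO[Si](C)(C)C(C)(C)C)=C(CO[Si](c3ccccc3)(c3ccccc3)C(C)(C)C)C[C@H](O)[C@H]12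
F7 | step 17 | 2α,6α-bis-TBS ether (12-OTBS, 17-OTBDPS) | CC1(C)C[C@H](O[Si](C)(C)C(C)(C)C)C[C@]2(C)C(CCO[Si](C)(C)C(C)(C)C)=C(CO[Si](c3ccccc3)(c3ccccc3)C(C)(C)C)C[C@H](O[Si](C)(C)C(C)(C)C)[C@H]12
F8 | step 17 | 12-alcohol (2α,6α-bis-OTBS, 17-OTBDPS) | CC1(C)C[C@H](O[Si](C)(C)C(C)(C)C)C[C@]2(C)C(CCO)=C(CO[Si](c3ccccc3)(c3ccccc3)C(C)(C)C)C[C@H](O[Si](C)(C)C(C)(C)C)[C@H]12
F9 | step 17 | 12-iodide (2α,6α-bis-OTBS, 17-OTBDPS) | CC1(C)C[C@H](O[Si](C)(C)C(C)(C)C)C[C@]2(C)C(CCI)=C(CO[Si](c3ccccc3)(c3ccccc3)C(C)(C)C)C[C@H](O[Si](C)(C)C(C)(C)C)[C@H]12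
F10 | step 17 | C12 alkylzinc iodide (2α,6α-bis-OTBS, 17-OTBDPS) | CC1(C)C[C@H](O[Si](C)(C)C(C)(C)C)C[C@]2(C)C(CC[Zn]I)=C(CO[Si](c3ccccc3)(c3ccccc3)C(C)(C)C)C[C@H](O[Si](C)(C)C(C)(C)C)[C@H]12
F11 | step 17 | 2α,6α-bis(tert-butyldimethylsilyloxy)-17-(tert-butyldiphenylsilyloxy)-5β-labda-8,13-dien-15,16-olide | CC1(C)C[C@H](O[Si](C)(C)C(C)(C)C)C[C@]2(C)C(CCC3=CC(=O)OC3)=C(CO[Si](c4ccccc4)(c4ccccc4)C(C)(C)C)C[C@H](O[Si](C)(C)C(C)(C)C)[C@H]12
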